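## Retrosynthetic overview

- The target, (4S,5S)-4,5-dihydroxy-5-[(1S)-1-hydroxyheptadecyl]cyclopent-2-en-1-one, is opened at C4–H: hydroxyl-directed mono-reduction of a 2-hydroxy-2-(1-hydroxyalkyl)cyclopent-4-ene-1,3-dione, in which C1' (S) sets C4 and C5 together.
- That enedione comes by desilylation from a spiro-silylene enedione, the oxidised form of a spiro-silylene 4-hydroxycyclopentenone. The latter is disconnected at C3–C4 (enone β-carbon to carbinol carbon) by photochemical ring contraction of a 3-substituted 4H-pyran-4-one; ring contraction and oxidation are run as one operation.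
- Enabling feature: the ring C1(=O)–C2=C3–C4(OH)–C5 maps onto a 4-pyranone. C3 and C4 are the two carbons flanking the pyranone ring oxygen (C6 and C2), the C4 hydroxyl is that oxygen, and C5 is the pyranone α-carbon carrying the side chain; the C5–O bond is delivered from the C1' oxygen through a temporary O–Si–O tether.
- The pyranone carbinol comes from Corey–Bakshi–Shibata reduction of 3-heptadecanoyl-4H-pyran-4-one (the only catalyst-set stereocentre), made from icosane-2,4-dione and DMF dimethyl acetal.
- Ring order: pyranone ring (step 2); then the cyclopentenone ring together with the temporary dioxasilolane ring (step 5, pyranone ring consumed); the dioxasilolane is removed in step 6.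

Key step: step 5

Remark: the configurations at C4 and C5 created in the photochemical stage of step 5 are not relied on; both are erased at the enedione within the same step and set again in step 7.

## Route

Step 1
Reactants: 1 pentane-2,4-dione and 2 1-bromopentadecane
Product: 3 icosane-2,4-dione
Conditions: NaH, THF, 0 °C; n-BuLi, 0 °C; then 2, 0 °C to rt; 1 M HCl
Reagents that add atoms: none
Why: γ-alkylation of the acetylacetone dianion, whose more basic terminal carbanion should react with the primary bromide to give the 1,3-diketone regioselectively.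

Step 2
Reactants: 3 icosane-2,4-dione
Product: 6 3-heptadecanoyl-4H-pyran-4-one, via enaminodione 4 (not isolated), via bis-enaminone 5 (not isolated)
Conditions: Me2NCH(OMe)2 (4 equiv), toluene, 110 °C; then 2 M HCl, THF, rt
Reagents that add atoms: N,N-dimethylformamide dimethyl acetal, COC(OC)N(C)C; water, O
Why: twofold aminomethylenation (central CH2 first, then the acetyl CH3 in preference to the chain CH2) followed by acid hydrolysis and cyclocondensation with loss of dimethylamine is the enaminone route to 3-acyl-4-pyranones, and no stereocentre is involved.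

Step 3
Reactants: 6 3-heptadecanoyl-4H-pyran-4-one
Product: 7 3-[(1S)-1-hydroxyheptadecyl]-4H-pyran-4-one
Conditions: (R)-2-methyl-CBS-oxazaborolidine (0.5 equiv), BH3·SMe2 (1.2 equiv), THF, −30 °C; MeOH
Reagents that add atoms: none
Why: Corey–Bakshi–Shibata reduction, in which the sp2 pyranonyl group acts as the large and the n-alkyl chain as the small substituent, so that the (R)-catalyst should give the (S)-carbinol in the same sense as for aryl alkyl ketones.

Step 4
Reactants: 7 3-[(1S)-1-hydroxyheptadecyl]-4H-pyran-4-one
Product: 9 di-tert-butyl{[(1S)-1-(4-oxo-4H-pyran-3-yl)heptadecyl]oxy}silanol, via silyl triflate 8 (not isolated)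
Conditions: tBu2Si(OTf)2, 2,6-lutidine, CH2Cl2, 0 °C; then sat. aq. NaHCO3, rt
Reagents that add atoms: di-tert-butylsilyl bis(trifluoromethanesulfonate), CC(C)(C)[Si](OS(=O)(=O)C(F)(F)F)(OS(=O)(=O)C(F)(F)F)C(C)(C)C; water, O
Why: silylation of the secondary alcohol should stop at the mono-alkoxysilyl triflate because of the two tert-butyl groups, and bicarbonate hydrolysis of the remaining Si–OTf bond gives the stable di-tert-butylsilanol (the known preparation of tethered silanols), with C1' untouched.

Step 5
Reactants: 9 di-tert-butyl{[(1S)-1-(4-oxo-4H-pyran-3-yl)heptadecyl]oxy}silanol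
Product: 13 (4S)-2,2-di-tert-butyl-4-hexadecyl-1,3-dioxa-2-silaspiro[4.4]non-7-ene-6,9-dione, via oxyallyl zwitterion 10 (not isolated), via spiro-silylene hydroxyenone 11 (not isolated), via diastereomeric hydroxyenone 12 (not isolated)
Conditions: hν (254 nm, quartz), degassed MeCN (3 mM), rt; concentrate; then Dess–Martin periodinane, NaHCO3, CH2Cl2, 0 °C to rt
Reagents that add atoms: none
Why: Proposed new method: excitation of the cross-conjugated 4-pyranone should trigger the 4π-electrocyclisation that bonds pyranone C2 to C6 across the ring oxygen (the C3–C4 bond of the target, the ring oxygen becoming an epoxide) and give the bicyclic oxyallyl zwitterion 10, whose side-chain-bearing terminus is captured by the Si–OH oxygen before the enol opens the epoxide by β-elimination to unveil the enone and the C4 hydroxyl in 11 and 12. The closest known reactions are the photochemical ring contraction of 4-pyranones to 4-hydroxycyclopent-2-enones with capture of the zwitterion by water, alcohols or pendant hydroxyl groups, and the use of tethered di-tert-butylsilanols as internal oxygen nucleophiles toward epoxides and activated alkenes; new here are the silanol as the trap and a pyranone without alkyl groups at C2, C5 and C6. The cyclopentenone ring closes by an excited-state disrotatory 4π-electrocyclisation and the temporary 1,3-dioxa-2-silolane by 5-exo capture of the cation. C4 and C5 arise trans to each other because the nucleophile enters anti to the epoxide oxygen, but on either ring face relative to C1', which is why the crude mixture of 11 and 12 is oxidised at once by Dess–Martin periodinane (a known oxidation of secondary allylic alcohols) to the single enedione 13, in which C1' is the only stereocentre left. The step needs capture at the substituted oxyallyl terminus and capture faster than epoxide migration to a 2-pyranone: the two-atom O–Si tether can reach only that terminus and makes the capture intramolecular.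

Step 6
Reactants: 13 (4S)-2,2-di-tert-butyl-4-hexadecyl-1,3-dioxa-2-silaspiro[4.4]non-7-ene-6,9-dione
Product: 14 2-hydroxy-2-[(1S)-1-hydroxyheptadecyl]cyclopent-4-ene-1,3-dione
Conditions: HF·pyridine, THF/pyridine, 0 °C; crude product used directly
Reagents that add atoms: none
Why: fluoride-mediated cleavage of both Si–O bonds of the five-membered di-tert-butylsilylene, under acidic conditions that should spare the base-sensitive β-hydroxy-1,3-dione (no retro-aldol).

Step 7
Reactants: 14 2-hydroxy-2-[(1S)-1-hydroxyheptadecyl]cyclopent-4-ene-1,3-dione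
Product: 15 (4S,5S)-4,5-dihydroxy-5-[(1S)-1-hydroxyheptadecyl]cyclopent-2-en-1-one
Conditions: Me4NBH(OAc)3 (1.3 equiv), MeCN/AcOH (1:1), −40 to −25 °C; aq. KNaC4H4O6 (sodium potassium tartrate)
Reagents that add atoms: none
Why: Evans–Saksena hydroxyl-directed reduction, in which the boron-bound C1' oxygen delivers hydride intramolecularly to the ring face that carries C1' (so the new C4–OH is cis to C5–OH), and the chair-like six-membered transition state with the C16 chain pseudo-equatorial and the ring carbonyl oxygen pseudo-axial selects the diastereotopic carbonyl that gives the anti-1,3-diol, so that C4 (S) and C5 (S) should both be set from C1' in one event.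

## Compound list

1 | pentane-2,4-dione | CC(=O)CC(C)=O | starting material
2 | 1-bromopentadecane | CCCCCCCCCCCCCCCBr | starting material
3 | icosane-2,4-dione | CCCCCCCCCCCCCCCCC(=O)CC(C)=O | intermediate
4 | 3-[(dimethylamino)methylidene]icosane-2,4-dione (enaminodione) | CCCCCCCCCCCCCCCCC(=O)C(=CN(C)C)C(C)=O | intermediate
5 | (1E)-1-(dimethylamino)-4-[(dimethylamino)methylidene]henicos-1-ene-3,5-dione (bis-enaminone) | CCCCCCCCCCCCCCCCC(=O)C(=CN(C)C)C(=O)/C=C/N(C)C | intermediate
6 | 3-heptadecanoyl-4H-pyran-4-one | CCCCCCCCCCCCCCCCC(=O)C1=COC=CC1=O | intermediate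
7 | 3-[(1S)-1-hydroxyheptadecyl]-4H-pyran-4-one | CCCCCCCCCCCCCCCC[C@H](O)C1=COC=CC1=O | intermediate
8 | di-tert-butyl{[(1S)-1-(4-oxo-4H-pyran-3-yl)heptadecyl]oxy}silyl trifluoromethanesulfonate | CCCCCCCCCCCCCCCC[C@H](O[Si](OS(=O)(=O)C(F)(F)F)(C(C)(C)C)C(C)(C)C)C1=COC=CC1=O | intermediate
9 | di-tert-butyl{[(1S)-1-(4-oxo-4H-pyran-3-yl)heptadecyl]oxy}silanol | CCCCCCCCCCCCCCCC[C@H](O[Si](O)(C(C)(C)C)C(C)(C)C)C1=COC=CC1=O | intermediate
10 | oxyallyl zwitterion (6-oxabicyclo[3.1.0]hex-3-en-2-ylium-3-olate carrying the (1S)-silanol side chain at C2; epoxide on either face) | CCCCCCCCCCCCCCCC[C@H](O[Si](O)(C(C)(C)C)C(C)(C)C)[C+]1C2OC2C=C1[O-] | intermediate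
11 | (4S,5R,9R)-2,2-di-tert-butyl-4-hexadecyl-9-hydroxy-1,3-dioxa-2-silaspiro[4.4]non-7-en-6-one | CCCCCCCCCCCCCCCC[C@@H]1O[Si](C(C)(C)C)(C(C)(C)C)O[C@@]12C(=O)C=C[C@H]2O | intermediate
12 | (4S,5S,9S)-2,2-di-tert-butyl-4-hexadecyl-9-hydroxy-1,3-dioxa-2-silaspiro[4.4]non-7-en-6-one | CCCCCCCCCCCCCCCC[C@@H]1O[Si](C(C)(C)C)(C(C)(C)C)O[C@]12C(=O)C=C[C@@H]2O | intermediate
13 | (4S)-2,2-di-tert-butyl-4-hexadecyl-1,3-dioxa-2-silaspiro[4.4]non-7-ene-6,9-dione | CCCCCCCCCCCCCCCC[C@@H]1O[Si](C(C)(C)C)(C(C)(C)C)OC12C(=O)C=CC2=O | intermediate
14 | 2-hydroxy-2-[(1S)-1-hydroxyheptadecyl]cyclopent-4-ene-1,3-dione | CCCCCCCCCCCCCCCC[C@H](O)C1(O)C(=O)C=CC1=O | intermediate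
15 | (4S,5S)-4,5-dihydroxy-5-[(1S)-1-hydroxyheptadecyl]cyclopent-2-en-1-one | CCCCCCCCCCCCCCCC[C@H](O)[C@@]1(O)C(=O)C=C[C@@H]1O | target

## Step count and risks

Total step count: 7. Longest linear sequence: 7 (steps 1 to 7).

Steps most likely to fail:

1. Step 5 (proposed new method). The silanol may not intercept the zwitterion before the epoxide migrates to give a 2-pyranone or the zwitterion reverts. The electrocyclisation may be inefficient for a pyranone lacking substituents at C2, C5 and C6, and the enone photoproducts may undergo secondary photolysis before they are oxidised. Fallback with known chemistry, setting out from 7 and returning at 14: the free carbinol 7 is irradiated (254 nm) in acetonitrile–water, the established intermolecular water capture of the pyranone-derived zwitterion. This should give the 4,5-trans triols (4R,5S)-4,5-dihydroxy-5-[(1S)-1-hydroxyheptadecyl]cyclopent-2-en-1-one F1 and its (4S,5R)-diastereomer, (4S,5R)-4,5-dihydroxy-5-[(1S)-1-hydroxyheptadecyl]cyclopent-2-en-1-one F2, with any regioisomer from capture at the unsubstituted terminus removed by chromatography. Activated MnO2 in CH2Cl2 then oxidises only the allylic C4 hydroxyl of both to 14, so that steps 4 and 6 fall away.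

2. Step 7. Hydride may be delivered through a boat-like array to the other diastereotopic carbonyl, or from the tertiary hydroxyl, or a second time to the product enone. Fallback setting out from 14 and returning at 15: an Evans–Tishchenko reduction, with SmI2 pre-mixed with excess acetaldehyde to form the trivalent samarium catalyst (THF, −10 °C). Hydride is transferred from the C1' hemiacetal through a samarium-bridged bicyclic transition state and the directing oxygen is left acetylated, so a second directed reduction is excluded. The product is (1S)-1-[(1R,5S)-1,5-dihydroxy-2-oxocyclopent-3-en-1-yl]heptadecyl acetate F3 (the 1'-O-acetate of 15). Neutral enzymatic deacetylation (Candida antarctica lipase B, KH2PO4/K2HPO4 buffer pH 7/MeCN) then gives 15.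

3. Step 3. The basic pyranone carbonyl may sequester the oxazaborolidine or borane, the doubly activated C2=C3 bond may undergo conjugate reduction, or the enantioselectivity may be eroded. Fallback setting out from 6 and returning at 7: Luche reduction (NaBH4, CeCl3·7H2O, MeOH, −40 °C) to racemic 3-(1-hydroxyheptadecyl)-4H-pyran-4-one F4. This is followed by acylative kinetic resolution with a chiral isothiourea catalyst (benzotetramisole, the enantiomer that acylates the (R)-carbinol), isobutyric anhydride and iPr2NEt in CHCl3. The (R)-enantiomer is removed as (1R)-1-(4-oxo-4H-pyran-3-yl)heptadecyl 2-methylpropanoate F5, and the unreacted (S)-alcohol is 7.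

Further compounds
F1 | step 5 | (4R,5S)-4,5-dihydroxy-5-[(1S)-1-hydroxyheptadecyl]cyclopent-2-en-1-one | CCCCCCCCCCCCCCCC[C@H](O)[C@@]1(O)C(=O)C=C[C@H]1O
F2 | step 5 | (4S,5R)-4,5-dihydroxy-5-[(1S)-1-hydroxyheptadecyl]cyclopent-2-en-1-one | CCCCCCCCCCCCCCCC[C@H](O)[C@]1(O)C(=O)C=C[C@@H]1O
F3 | step 7 | (1S)-1-[(1R,5S)-1,5-dihydroxy-2-oxocyclopent-3-en-1-yl]heptadecyl acetate | CCCCCCCCCCCCCCCC[C@H](OC(C)=O)[C@@]1(O)C(=O)C=C[C@@H]1O
F4 | step 3 | racemic 3-(1-hydroxyheptadecyl)-4H-pyran-4-one | CCCCCCCCCCCCCCCCC(O)C1=COC=CC1=O
F5 | step 3 | (1R)-1-(4-oxo-4H-pyran-3-yl)heptadecyl 2-methylpropanoate | CCCCCCCCCCCCCCCC[C@@H](OC(=O)C(C)C)C1=COC=CC1=O
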